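**Remark on the chemistry (assumption):** ring atoms are labelled C1–C6 (C1 carries the side chain, C2 the secondary methyl group, C3–C6 the four oxygens) and chain atoms C7–C12 (C7 on the pyranone, C12 on C1). These labels also serve as locants in the names of ring compounds from 10 onward; in them the target is (1R,2S,3R,4R,5S,6S). Compounds 1, 3, 16, 17 and both enantiomers of the imidazolidinone organocatalyst are taken to be commercial.

## The problem

Amaurone B joins a 2-methoxy-3,5-dimethyl-4-pyranone through an all-E triene (C7–C12) to a cyclohexane in which every ring carbon is a stereocentre and two of them (C3, C5) are tertiary carbinols. The feature that decides the plan is the way the ring is divided into two faces: the oxygens on C3, C4, C5 and C6 all lie on one face, while the C1 side chain, the C2 methyl group and the methyl groups of C3 and C5 lie on the other. The oxygens at C3 and C6 are therefore 1,4-cis across the ring and enclose the cis-vicinal pair C4/C5. This is the pattern left when a cyclohexa-1,3-diene (C3=C4–C5=C6) takes up O2 at its termini and is then cis-dihydroxylated at the remaining C4=C5 bond. Such a diene keeps only C1 and C2, so these two must control the other four, and C2 (H, CH3) is the one centre that has to be set in the absolute sense. In the preferred chair the C2 methyl is axial and the C1 substituent equatorial, so a hydride that has to make the C4 or C6 carbinol from a ketone would be misdirected; those oxygens are better delivered as C–O bonds to sp2 carbons. The triene is sensitive to light, singlet oxygen and OsO4, so it cannot be present during the ring oxidations. A carbonyl on C1 next to an oxygenated C6 would invite β-elimination, and the two secondary acetates sit beside free tertiary hydroxyls, so they are best introduced last.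

## Retrosynthesis

**25 from 24 (two O–acyl bonds).** Only the C4 and C6 hydroxyls of tetraol 24 are secondary, so the acetates can be put on in the last step without protecting groups. The forward reaction only has to distinguish equatorial secondary from axial tertiary hydroxyls.

**24 from 15 and 23 (C8–C9).** This sp2–sp2 bond lies in the middle of the triene and divides the molecule into a dienyl boronate 15 that carries all six stereocentres and the flat iodovinyl pyranone 23. A cut at C10–C11 would need a trisubstituted alkenyl metal on the ring fragment. An olefination at C11=C12 late in the route would need a C1 aldehyde β to the C6 oxygen. The coupling must keep both alkene geometries and tolerate four free hydroxyls.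

**23 from 21, 20, 16 and 17 (pyranone O1–C2, then C–C of the triketide).** The methoxypyranone is made in the usual way from a 3,5-diketo ester by lactonisation and O-methylation. The (E)-iodoalkene is bought with acid 17, so no alkene geometry has to be made on this side.

**15 from 14, 13 and 12 (C9=C10, then oxidation level of C10).** C9 and boron are added to enal 14 by a one-carbon olefination. C10 is carried as an ester up to tetraol 12, so that C11=C12 stays electron-poor while the ring is oxidised. The allylic oxidation 13 to 14 comes after the ring has lost its own allylic alcohols.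

**12 from 10 (C4–O and C5–O).** The two hydroxyls of ene-diol 10 lie on the face that must also receive the last two oxygens, so a hydrogen-bond-directed osmylation is asked to add syn to them. The reverse order (osmylation of a diene first) would send the second oxidation anti to the first diol.

**10 from 8 (C3–O and C6–O; key step).** Cutting both bonds gives diene 8 and O2. The precursor has two stereocentres and no oxygen on the ring; the product has four stereocentres including a tertiary carbinol. The forward reaction must choose the face opposite the C1 and C2 substituents and the ring diene over the side-chain alkene.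

**8 from 7 and 5 (C11=C12, then C1–H).** The enoate is made by a Wittig reaction on the β,γ-unsaturated aldehyde 7. Aldehyde 7 is the kinetic protonation product of the trienolate of the conjugated dienal 5, so C1 is made from C2 (proton anti to the axial methyl group, cis product). All stereochemical information other than C2 is thus discarded on the way to 5 and rebuilt by relay.

**5 from 2 and 3 (C2–C3 and C1–C6), 2 from 1.** Dienal 5 is the formal [4+2] adduct of crotonaldehyde 3 with the silyl dienol ether 2 of 2-methylpent-2-enal 1, after loss of silanol. In this pairing the polarity is matched: the oxygen terminus of 2 bonds to the α-carbon of the enal and the methyl-bearing terminus to its β-carbon. A chiral secondary amine sets C2, the only stereocentre that has to survive.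

## Roads not taken

**Alternative 1:** the most obvious plan follows the likely biogenesis and cuts the C1–C2 ring bond. Thermal disrotatory 6π-electrocyclisation of the (2E,4E,6Z,8E)-tetraene ester A1 would give the cis-diene A2, which is the racemate of 8, and the oxidations would follow as here. A1 is achiral and nothing in it lets a catalyst choose the sense of ring closure: Lewis-acid acceleration of triene closure needs an acyl group on an inner triene carbon, and here those carbons become C6 and C3, which carry H and CH3. A2 would have to be resolved with loss of half the material. The (6Z)-trisubstituted alkene of A1 also costs about as many steps as the four that lead to enantioenriched 8 in the chosen plan.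

**Alternative 2:** cut the C2–CH3 bond and take the whole ring from an arene. Dearomatising ortho-addition of methyllithium to the oxazoline A3 of 3,5-dimethylbenzoic acid, then protonation of the azaenolate at C1 anti to the new methyl group, would give diene A4 in one step. This is the shortest plan on paper. However, additions of organolithiums to benzene rings that are not metal-complexed are limited to branched alkyllithiums, and methyllithium would rather lithiate the ring. The methyl groups at C3 and C5 also sit on the carbons that must carry the negative charge of the adduct. In A4 the C1–H is α to the C=N bond and doubly allylic, so it would reconjugate, and removal of the auxiliary costs three further operations.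

**Alternative 3:** start from the C3 carbinol. Oxidative para-hydroxylation of phenol A5 would give p-quinol A6, and its hydroxyl group would then direct dihydroxylation of C4=C5 and hydrogenation of C1=C2 before the C6 ketone is reduced. A6 has two different enone arms and is formed as a racemate, with no general catalyst to set C3. C1=C2 is tetrasubstituted. The C6 hydride would have to arrive syn-axial to the C2 methyl group, while the β-hydroxyls direct reagents to the wrong face. The chosen plan makes C6–O and C4–O as bonds to alkene carbons and needs no ketone reduction.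

Key step: step 5

## Route

**Step 1**
Reactants: 1 (E)-2-methylpent-2-enal
Product: 2 tert-butyl(dimethyl){[(1E,3E)-2-methylpenta-1,3-dien-1-yl]oxy}silane
Conditions: TBSOTf, Et3N, Et2O, 0 °C to rt
Reagents that add atoms: tert-butyldimethylsilyl triflate, CC(C)(C)[Si](C)(C)OS(=O)(=O)C(F)(F)F
Why: Soft enolisation (O-silylation of the enal, γ-deprotonation by the amine) gives the 1-siloxy diene; the s-trans enal leads to the (1E) enol ether and the new C3=C4 bond forms E, the geometry that lets the diene reach its s-cis form.

**Step 2**
Reactants: 2 tert-butyl(dimethyl){[(1E,3E)-2-methylpenta-1,3-dien-1-yl]oxy}silane; 3 (E)-but-2-enal (crotonaldehyde)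
Product: 5 (6R)-3,5,6-trimethylcyclohexa-1,3-diene-1-carbaldehyde (both C5 epimers), via siloxy cycloadduct 4 (not isolated)
Conditions: (2R,5R)-5-benzyl-2-tert-butyl-3-methylimidazolidin-4-one·CF3CO2H (20 mol %), CH2Cl2, H2O (1 equiv), −40 °C; then DBU, 0 °C to rt
Reagents that add atoms: none
Why: Iminium-ion-catalysed Diels–Alder reaction of an enal (it may run stepwise as a vinylogous Mukaiyama–Michael/aldol sequence with the same outcome): the siloxy terminus makes C4 of 2 the nucleophilic end, so it bonds to C3 of the enal and gives the 3,5,6-trimethyl pattern; the benzyl group of the catalyst covers one face of the (E)-iminium ion, so the diene adds to the Si face of C3 of 3 and C6 of 5 becomes R (the sense known for additions of π-nucleophiles to crotonaldehyde with this catalyst series); E1cB loss of silanol from 4 removes the other stereocentres except C5, which disappears in step 3.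

**Step 3**
Reactants: 5 (6R)-3,5,6-trimethylcyclohexa-1,3-diene-1-carbaldehyde
Product: 7 (1S,6S)-3,5,6-trimethylcyclohexa-2,4-diene-1-carbaldehyde, via potassium trienolate 6 (not isolated)
Conditions: KN(SiMe3)2, THF, −78 to −40 °C; cannulated into AcOH, THF, −78 °C; cold aqueous work-up, used at once
Reagents that add atoms: none
Why: Deconjugative kinetic α-protonation of an extended enolate, as in the deconjugation of enones and dienoates through their dienolates: C5–H is the only proton whose loss gives a carbonyl-stabilised anion, so both epimers of 5 converge on 6; in 6 the C6 methyl group is held pseudoaxial by allylic strain against the C5 methyl group and the exocyclic enolate, and the proton reaches C1 from the opposite face, which sets formyl and methyl cis.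

**Step 4**
Reactants: 7 (1S,6S)-3,5,6-trimethylcyclohexa-2,4-diene-1-carbaldehyde
Product: 8 ethyl (2E)-2-methyl-3-[(1R,6S)-3,5,6-trimethylcyclohexa-2,4-dien-1-yl]prop-2-enoate
Conditions: Ph3P=C(CH3)CO2Et, CH2Cl2, 0 °C to rt
Reagents that add atoms: ethyl 2-(triphenyl-λ5-phosphanylidene)propanoate, CCOC(=O)C(C)=P(c1ccccc1)(c1ccccc1)c1ccccc1
Why: Wittig reaction of a stabilised ylide, which gives the (E)-trisubstituted enoate; the ylide is too weak a base to enolise 7, so the labile β,γ-unsaturated aldehyde is trapped before it can reconjugate, and the ester deactivates the new alkene for the two oxidations that follow.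

**Step 5**
Reactants: 8 ethyl (2E)-2-methyl-3-[(1R,6S)-3,5,6-trimethylcyclohexa-2,4-dien-1-yl]prop-2-enoate
Product: 10 ethyl (2E)-3-[(1R,2S,3R,6S)-3,6-dihydroxy-2,3,5-trimethylcyclohex-4-en-1-yl]-2-methylprop-2-enoate, via endoperoxide 9 (not isolated)
Conditions: O2, tetraphenylporphyrin (cat.), visible light, CH2Cl2, −40 °C; then thiourea, MeOH, −40 °C to rt
Reagents that add atoms: dioxygen, O=O
Why: Singlet oxygen adds suprafacially to the s-cis diene C3=C4–C5=C6 in a [4+2] cycloaddition, the reaction by which 5-substituted cyclohexa-1,3-dienes such as α-terpinene and α-phellandrene give bicyclic endoperoxides. The ring closed is the 2,3-dioxabicyclo[2.2.2]oct-5-ene of 9, formed by concerted (possibly asynchronous) bonding of O2 to C3 and C6. Both new stereocentres, C3 and C6, are set by the C2 methyl group, which allylic 1,2-strain against the C3 methyl group holds pseudoaxial on the α-face, and by the cis C1 side chain on the same face, so that O2 can approach only the β-face. Thiourea then cleaves only the O–O bond, with retention at both carbons, and gives the cis-1,4-diol under neutral conditions that avoid Kornblum–DeLaMare opening at C6–H. The step needs facial selectivity (secured as above), cycloaddition rather than ene reaction (favoured by the locked s-cis trisubstituted diene, although the axial C1–H on the β-face is a possible ene donor) and reaction at the ring diene rather than at C11=C12 (secured by conjugation of that alkene with the ester, which makes it inert to electrophilic singlet oxygen). In one operation two C–O bonds and two stereocentres, one of them the tertiary carbinol C3, are made, and the remaining C4=C5 bond is left flanked by two β-hydroxyls for the next step.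

**Step 6**
Reactants: 10 ethyl (2E)-3-[(1R,2S,3R,6S)-3,6-dihydroxy-2,3,5-trimethylcyclohex-4-en-1-yl]-2-methylprop-2-enoate
Product: 12 ethyl (2E)-2-methyl-3-[(1R,2S,3R,4R,5S,6S)-3,4,5,6-tetrahydroxy-2,3,5-trimethylcyclohexyl]prop-2-enoate, via osmate ester 11 (not isolated)
Conditions: OsO4 (1.05 equiv), TMEDA, CH2Cl2, −78 °C; then sat. aq. Na2SO3, THF, reflux
Reagents that add atoms: osmium tetroxide, O=[Os](=O)(=O)=O
Why: Hydrogen-bond-directed dihydroxylation with the OsO4·TMEDA complex, known for cyclic allylic alcohols: the tertiary C3 hydroxyl and the secondary C6 hydroxyl, both on the β-face, bind the reagent and deliver it to that face of C4=C5, which is also the face free of the C3 and C2 methyl groups, so C4 and C5 are set cis to the other oxygens; one equivalent at −78 °C should leave the ester-conjugated C11=C12 alone, and sulfite releases the tetraol from the ester of hexavalent osmium.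

**Step 7**
Reactants: 12 ethyl (2E)-2-methyl-3-[(1R,2S,3R,4R,5S,6S)-3,4,5,6-tetrahydroxy-2,3,5-trimethylcyclohexyl]prop-2-enoate
Product: 13 (2E)-2-methyl-3-[(1R,2S,3R,4R,5S,6S)-3,4,5,6-tetrahydroxy-2,3,5-trimethylcyclohexyl]prop-2-en-1-ol
Conditions: i-Bu2AlH (excess), THF–CH2Cl2, −78 to 0 °C; aq. Rochelle salt
Reagents that add atoms: none
Why: 1,2-Reduction of the enoate by i-Bu2AlH (excess to allow for the four hydroxyls) gives the allylic alcohol without touching the alkene or any stereocentre.

**Step 8**
Reactants: 13 (2E)-2-methyl-3-[(1R,2S,3R,4R,5S,6S)-3,4,5,6-tetrahydroxy-2,3,5-trimethylcyclohexyl]prop-2-en-1-ol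
Product: 14 (2E)-2-methyl-3-[(1R,2S,3R,4R,5S,6S)-3,4,5,6-tetrahydroxy-2,3,5-trimethylcyclohexyl]prop-2-enal
Conditions: MnO2 (activated, excess), acetone, rt, short reaction time
Reagents that add atoms: none
Why: MnO2 oxidises only the primary allylic alcohol; the ring hydroxyls are no longer allylic, which is why this oxidation is placed after step 6.

**Step 9**
Reactants: 14 (2E)-2-methyl-3-[(1R,2S,3R,4R,5S,6S)-3,4,5,6-tetrahydroxy-2,3,5-trimethylcyclohexyl]prop-2-enal
Product: 15 2-{(1E,3E)-3-methyl-4-[(1R,2S,3R,4R,5S,6S)-3,4,5,6-tetrahydroxy-2,3,5-trimethylcyclohexyl]buta-1,3-dien-1-yl}-4,4,5,5-tetramethyl-1,3,2-dioxaborolane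
Conditions: CrCl2 (8 equiv), Cl2CHB(pin) (2 equiv), LiI (4 equiv), THF, rt
Reagents that add atoms: 2-(dichloromethyl)-4,4,5,5-tetramethyl-1,3,2-dioxaborolane, ClC(Cl)B1OC(C)(C)C(C)(C)O1
Why: Takai–Utimoto-type boryl olefination: the geminal dichromium species formed from the dihalomethylboronate and divalent chromium adds to the aldehyde and eliminates to give the (E)-alkenyl boronate; divalent chromium tolerates free hydroxyls and the enal geometry is kept.

**Step 10**
Reactants: 16 ethyl 2-methyl-3-oxopentanoate; 17 (E)-3-iodo-2-methylprop-2-enoic acid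
Product: 20 ethyl (6E)-7-iodo-2,4,6-trimethyl-3,5-dioxohept-6-enoate, via dilithium dianion 18 (not isolated), via acyl imidazole 19 (not isolated)
Conditions: 16, LiN(i-Pr)2 (2.1 equiv), THF, −78 to 0 °C; 19 (from 17, 1,1′-carbonyldiimidazole, THF, rt; 0.5 equiv), −78 °C; AcOH, −78 °C
Reagents that add atoms: none
Why: γ-Acylation of a β-keto ester dianion by an acyl imidazole (Claisen-type condensation), the standard entry to 3,5-diketo esters; two equivalents of dianion are used because the product is deprotonated, the cold acidic quench keeps the iodoalkene untouched, and the alkene geometry comes from 17.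

**Step 11**
Reactants: 20 ethyl (6E)-7-iodo-2,4,6-trimethyl-3,5-dioxohept-6-enoate
Product: 21 4-hydroxy-6-[(1E)-1-iodoprop-1-en-2-yl]-3,5-dimethyl-2H-pyran-2-one
Conditions: DBU, toluene, rt to 60 °C
Reagents that add atoms: none
Why: Base-mediated lactonisation of a 3,5-diketo ester: the enol oxygen at C5 attacks the ester carbonyl (6-exo-trig) and ethanol is lost, which gives the 4-hydroxy-2-pyranone, the usual route to this ring.

**Step 12**
Reactants: 21 4-hydroxy-6-[(1E)-1-iodoprop-1-en-2-yl]-3,5-dimethyl-2H-pyran-2-one
Product: 23 2-[(1E)-1-iodoprop-1-en-2-yl]-6-methoxy-3,5-dimethyl-4H-pyran-4-one, via pyrylium triflate 22 (not isolated)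
Conditions: MeOTf, CH2Cl2, rt; then aq. NaHCO3
Reagents that add atoms: methyl triflate, COS(=O)(=O)C(F)(F)F
Why: A hard methylating agent alkylates the lactone carbonyl oxygen of a 4-hydroxy-2-pyranone; the 2-methoxypyrylium salt 22 then loses the proton of the 4-hydroxyl on basic work-up and gives the 2-methoxy-4-pyranone rather than the isomeric 4-methoxy-2-pyranone.

**Step 13**
Reactants: 15 2-{(1E,3E)-3-methyl-4-[(1R,2S,3R,4R,5S,6S)-3,4,5,6-tetrahydroxy-2,3,5-trimethylcyclohexyl]buta-1,3-dien-1-yl}-4,4,5,5-tetramethyl-1,3,2-dioxaborolane; 23 2-[(1E)-1-iodoprop-1-en-2-yl]-6-methoxy-3,5-dimethyl-4H-pyran-4-one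
Product: 24 2-{(2E,4E,6E)-6-methyl-7-[(1R,2S,3R,4R,5S,6S)-3,4,5,6-tetrahydroxy-2,3,5-trimethylcyclohexyl]hepta-2,4,6-trien-2-yl}-6-methoxy-3,5-dimethyl-4H-pyran-4-one
Conditions: Pd(PPh3)4 (5 mol %), aq. K3PO4, THF, 40 °C, dark
Reagents that add atoms: none
Why: Suzuki–Miyaura coupling of an alkenyl boronate with an alkenyl iodide joins C8 and C9 with retention of both alkene geometries; free hydroxyls are tolerated and the phosphate base leaves the pyranone intact.

**Step 14**
Reactants: 24 2-{(2E,4E,6E)-6-methyl-7-[(1R,2S,3R,4R,5S,6S)-3,4,5,6-tetrahydroxy-2,3,5-trimethylcyclohexyl]hepta-2,4,6-trien-2-yl}-6-methoxy-3,5-dimethyl-4H-pyran-4-one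
Product: 25 Amaurone B
Conditions: Ac2O, pyridine, DMAP (cat.), CH2Cl2, 0 °C to rt, dark
Reagents that add atoms: acetic anhydride, CC(=O)OC(C)=O
Why: Acylation with Ac2O and DMAP esterifies the two equatorial secondary hydroxyls at C4 and C6, while the axial tertiary hydroxyls at C3 and C5 do not react under these conditions, so the diacetate formed is the target.

## Compound list

1 | (E)-2-methylpent-2-enal | O=C/C(C)=C/CC | starting material
2 | tert-butyl(dimethyl){[(1E,3E)-2-methylpenta-1,3-dien-1-yl]oxy}silane | C/C=C/C(C)=C/O[Si](C)(C)C(C)(C)C | intermediate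
3 | (E)-but-2-enal (crotonaldehyde) | C/C=C/C=O | starting material
4 | (6R)-2-[(tert-butyldimethylsilyl)oxy]-3,5,6-trimethylcyclohex-3-ene-1-carbaldehyde (epimers at C1, C2, C5) | O=CC1C(O[Si](C)(C)C(C)(C)C)C(C)=CC(C)[C@H]1C | intermediate (not isolated)
5 | (6R)-3,5,6-trimethylcyclohexa-1,3-diene-1-carbaldehyde (both C5 epimers) | O=CC1=CC(C)=CC(C)[C@H]1C | intermediate
6 | potassium [(6R)-3,5,6-trimethylcyclohexa-2,4-dien-1-ylidene]methanolate | [K+].[O-]C=C1C=C(C)C=C(C)[C@H]1C | intermediate (not isolated)
7 | (1S,6S)-3,5,6-trimethylcyclohexa-2,4-diene-1-carbaldehyde (formyl and C6 methyl cis) | O=C[C@@H]1[C@H](C)C(C)=CC(C)=C1 | intermediate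
8 | ethyl (2E)-2-methyl-3-[(1R,6S)-3,5,6-trimethylcyclohexa-2,4-dien-1-yl]prop-2-enoate | CCOC(=O)/C(C)=C/[C@@H]1[C@H](C)C(C)=CC(C)=C1 | intermediate
9 | ethyl (2E)-2-methyl-3-(4,6,8-trimethyl-2,3-dioxabicyclo[2.2.2]oct-5-en-7-yl)prop-2-enoate, peroxide bridge C3–O–O–C6 on the face opposite the C1 and C2 substituents | CCOC(=O)/C(C)=C/[C@@H]2[C@H](C)[C@@]3(C)OO[C@@H]2C(C)=C3 | intermediate (not isolated)
10 | ethyl (2E)-3-[(1R,2S,3R,6S)-3,6-dihydroxy-2,3,5-trimethylcyclohex-4-en-1-yl]-2-methylprop-2-enoate | CCOC(=O)/C(C)=C/[C@@H]2[C@H](C)[C@@](C)(O)C=C(C)[C@H]2O | intermediate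
11 | TMEDA-ligated dioxo-osmium (hexavalent) 4,5-diolate of tetraol ester 12 | CCOC(=O)/C(C)=C/[C@@H]1[C@H](C)[C@@](C)(O)[C@H]2O[Os-2]3(=O)(=O)(O[C@@]2(C)[C@H]1O)[N+](C)(C)CC[N+]3(C)C | intermediate (not isolated)
12 | ethyl (2E)-2-methyl-3-[(1R,2S,3R,4R,5S,6S)-3,4,5,6-tetrahydroxy-2,3,5-trimethylcyclohexyl]prop-2-enoate | CCOC(=O)/C(C)=C/[C@@H]2[C@H](C)[C@@](C)(O)[C@@H](O)[C@@](C)(O)[C@H]2O | intermediate
13 | (2E)-2-methyl-3-[(1R,2S,3R,4R,5S,6S)-3,4,5,6-tetrahydroxy-2,3,5-trimethylcyclohexyl]prop-2-en-1-ol | OC/C(C)=C/[C@@H]1[C@H](C)[C@@](C)(O)[C@@H](O)[C@@](C)(O)[C@H]1O | intermediate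
14 | (2E)-2-methyl-3-[(1R,2S,3R,4R,5S,6S)-3,4,5,6-tetrahydroxy-2,3,5-trimethylcyclohexyl]prop-2-enal | O=C/C(C)=C/[C@@H]1[C@H](C)[C@@](C)(O)[C@@H](O)[C@@](C)(O)[C@H]1O | intermediate
15 | 2-{(1E,3E)-3-methyl-4-[(1R,2S,3R,4R,5S,6S)-3,4,5,6-tetrahydroxy-2,3,5-trimethylcyclohexyl]buta-1,3-dien-1-yl}-4,4,5,5-tetramethyl-1,3,2-dioxaborolane | CC1(C)OB(/C=C/C(C)=C/[C@@H]2[C@H](C)[C@@](C)(O)[C@@H](O)[C@@](C)(O)[C@H]2O)OC1(C)C | intermediate
16 | ethyl 2-methyl-3-oxopentanoate | CCC(=O)C(C)C(=O)OCC | starting material
17 | (E)-3-iodo-2-methylprop-2-enoic acid | OC(=O)/C(C)=C/I | starting material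
18 | dilithium dianion of 16 | [Li+].[Li+].CC=C([O-])C(C)=C([O-])OCC | intermediate (not isolated)
19 | (2E)-1-(1H-imidazol-1-yl)-3-iodo-2-methylprop-2-en-1-one | O=C(/C(C)=C/I)n1ccnc1 | intermediate (not isolated)
20 | ethyl (6E)-7-iodo-2,4,6-trimethyl-3,5-dioxohept-6-enoate (diastereomers and enol forms) | CCOC(=O)C(C)C(=O)C(C)C(=O)/C(C)=C/I | intermediate
21 | 4-hydroxy-6-[(1E)-1-iodoprop-1-en-2-yl]-3,5-dimethyl-2H-pyran-2-one | Cc1c(O)c(C)c(/C(C)=C/I)oc1=O | intermediate
22 | 4-hydroxy-6-[(1E)-1-iodoprop-1-en-2-yl]-2-methoxy-3,5-dimethylpyrylium triflate | COc1[o+]c(/C(C)=C/I)c(C)c(O)c1C.[O-]S(=O)(=O)C(F)(F)F | intermediate (not isolated)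
23 | 2-[(1E)-1-iodoprop-1-en-2-yl]-6-methoxy-3,5-dimethyl-4H-pyran-4-one | COc1oc(/C(C)=C/I)c(C)c(=O)c1C | intermediate
24 | 2-{(2E,4E,6E)-6-methyl-7-[(1R,2S,3R,4R,5S,6S)-3,4,5,6-tetrahydroxy-2,3,5-trimethylcyclohexyl]hepta-2,4,6-trien-2-yl}-6-methoxy-3,5-dimethyl-4H-pyran-4-one | COc1oc(/C(C)=C/C=C/C(C)=C/[C@@H]2[C@H](C)[C@@](C)(O)[C@@H](O)[C@@](C)(O)[C@H]2O)c(C)c(=O)c1C | intermediate
25 | Amaurone B (4,6-diacetate of 24) | COc1oc(/C(C)=C/C=C/C(C)=C/[C@@H]2[C@H](C)[C@@](C)(O)[C@@H](OC(C)=O)[C@@](C)(O)[C@H]2OC(C)=O)c(C)c(=O)c1C | target

## Step count and risks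

Total: 14 steps. Longest linear sequence: 11 steps (steps 1–9, 13, 14); the pyranone fragment takes 3 steps (10–12).

**Step 5 (key step).** The diene may be diverted into an ene reaction through the axial, doubly allylic C1–H, which would give a hydroperoxide and a conjugated triene. Some oxygen may also add to the hindered face. Fallback, from 8 back to 10: one equivalent of dimethyldioxirane in acetone at −40 °C should epoxidise a ring alkene from the β-face and give vinyl epoxide F1 (the regioisomeric epoxide at C3=C4 converges). With Pd(PPh3)4 and acetic acid, zerovalent palladium ionises the allylic C–O bond anti and acetate attacks the remote allyl terminus anti to the metal, a net cis-1,4 addition that should give hydroxy acetate F2. K2CO3 in ethanol then removes the acetyl group and returns diol 10.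

**Step 2.** A β-substituted enal and a 1,2,4-trisubstituted diene may combine too slowly, so that hydrolysis of 2 by the acidic medium takes over, and the enantioselectivity may be moderate. If the sense of induction proves opposite, the (2S,5S) catalyst is used. Fallback, from 2 back to 4: the Diels–Alder reaction is run with commercial (4R)-4-benzyl-3-[(E)-but-2-enoyl]-1,3-oxazolidin-2-one and Et2AlCl in CH2Cl2 at −78 °C, where the chelated s-cis imide is attacked opposite the benzyl group, to give imide cycloadduct F3. LiBH4 removes the auxiliary and gives siloxy alcohol F4, and Dess–Martin periodinane gives aldehyde 4, which is treated with DBU as in step 2.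

**Step 3.** The aldehyde enolate may undergo self-condensation, the proton may return to C5 or C3 (giving back 5), and 7 may reconjugate during work-up. Fallback, from 5 back to 7: Pinnick oxidation (NaClO2, NaH2PO4, 2-methylbut-2-ene) gives dienoic acid F5 and MeI/K2CO3 its methyl ester F6. The ester trienolate (LiN(i-Pr)2, THF–DMPU, −78 °C) is protonated with acetic acid at C1, anti to the axial methyl group, to give the deconjugated cis ester F7. i-Bu2AlH in toluene at −78 °C reduces F7 to aldehyde 7.

**Step 6.** The reagent may also attack C11=C12, part of the reaction may escape hydrogen-bond control, and the hindered osmate ester may hydrolyse slowly. Fallback, from 9 (isolated cold, without thiourea) back to 12: catalytic OsO4 with N-methylmorpholine N-oxide dihydroxylates the bicyclic alkene. In the bicycle the C1 and C2 substituents point toward C4=C5 and close the face anti to the peroxide, so the diol should form syn to the O–O bridge and give endoperoxide diol F8. Thiourea then reduces the peroxide to tetraol 12. Here the face is chosen by steric shielding in the bicycle instead of by hydrogen bonding.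

**Step 11.** An enolate oxygen of 20 may add to the iodine-bearing alkene carbon with loss of iodide (closure to a 4-pyranone) in competition with lactonisation. Fallback, from 16 and 19 back to 21, under neutral ring closure: 16 is saponified to 2-methyl-3-oxopentanoic acid F9, which is condensed with acetone (Ac2O, cat. H2SO4) to dioxinone F10. Its lithium dienolate (LiN(i-Pr)2, THF, −78 °C) is acylated by 19 to give keto dioxinone F11. Heating F11 in toluene at 110 °C releases acetone and acylketene F12, which is trapped by the enol oxygen of the C5 ketone and closes to hydroxypyranone 21.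

## Further compounds

F1 | step 5 | ethyl (2E)-3-[5,6-epoxy-2,3,5-trimethylcyclohex-3-en-1-yl]-2-methylprop-2-enoate, β-epoxide across C5–C6 opposite the C1 and C2 substituents | CCOC(=O)/C(C)=C/[C@@H]1[C@H](C)C(C)=C[C@@]2(C)O[C@@H]12
F2 | step 5 | ethyl (2E)-3-[(1R,2S,3R,6S)-3-acetoxy-6-hydroxy-2,3,5-trimethylcyclohex-4-en-1-yl]-2-methylprop-2-enoate | CCOC(=O)/C(C)=C/[C@@H]1[C@H](C)[C@@](C)(OC(C)=O)C=C(C)[C@H]1O
F3 | step 2 | (4R)-4-benzyl-3-{[(6R)-2-[(tert-butyldimethylsilyl)oxy]-3,5,6-trimethylcyclohex-3-en-1-yl]carbonyl}-1,3-oxazolidin-2-one | O=C(C1C(O[Si](C)(C)C(C)(C)C)C(C)=CC(C)[C@H]1C)N1[C@H](Cc2ccccc2)COC1=O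
F4 | step 2 | {(6R)-2-[(tert-butyldimethylsilyl)oxy]-3,5,6-trimethylcyclohex-3-en-1-yl}methanol | OCC1C(O[Si](C)(C)C(C)(C)C)C(C)=CC(C)[C@H]1C
F5 | step 3 | (6R)-3,5,6-trimethylcyclohexa-1,3-diene-1-carboxylic acid | OC(=O)C1=CC(C)=CC(C)[C@H]1C
F6 | step 3 | methyl (6R)-3,5,6-trimethylcyclohexa-1,3-diene-1-carboxylate | COC(=O)C1=CC(C)=CC(C)[C@H]1C
F7 | step 3 | methyl (1S,6S)-3,5,6-trimethylcyclohexa-2,4-diene-1-carboxylate | COC(=O)[C@@H]1[C@H](C)C(C)=CC(C)=C1
F8 | step 6 | ethyl (2E)-3-(5,6-dihydroxy-4,6,8-trimethyl-2,3-dioxabicyclo[2.2.2]oct-7-yl)-2-methylprop-2-enoate, diol syn to the peroxide bridge | CCOC(=O)/C(C)=C/[C@@H]2[C@H](C)[C@@]3(C)OO[C@@H]2[C@](C)(O)[C@@H]3O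
F9 | step 11 | 2-methyl-3-oxopentanoic acid | CCC(=O)C(C)C(=O)O
F10 | step 11 | 6-ethyl-2,2,5-trimethyl-4H-1,3-dioxin-4-one | CCC1=C(C)C(=O)OC(C)(C)O1
F11 | step 11 | 6-[(4E)-5-iodo-4-methyl-3-oxopent-4-en-2-yl]-2,2,5-trimethyl-4H-1,3-dioxin-4-one | CC(C(=O)/C(C)=C/I)C1=C(C)C(=O)OC(C)(C)O1
F12 | step 11 | (6E)-7-iodo-2,4,6-trimethylhepta-1,6-diene-1,3,5-trione (acylketene) | O=C=C(C)C(=O)C(C)C(=O)/C(C)=C/I
A1 | alternative 1 | ethyl (2E,4E,6Z,8E)-2,6,8-trimethyldeca-2,4,6,8-tetraenoate | CCOC(=O)/C(C)=C/C=C/C(C)=C\C(C)=C\C
A2 | alternative 1 | racemic ethyl (2E)-2-methyl-3-[cis-3,5,6-trimethylcyclohexa-2,4-dien-1-yl]prop-2-enoate (racemate of 8, one enantiomer drawn) | CCOC(=O)/C(C)=C/[C@@H]1[C@H](C)C(C)=CC(C)=C1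
A3 | alternative 2 | (4R)-2-(3,5-dimethylphenyl)-4-(propan-2-yl)-4,5-dihydro-1,3-oxazole | Cc1cc(C)cc(c1)C1=N[C@H](C(C)C)CO1
A4 | alternative 2 | (4R)-4-(propan-2-yl)-2-[(1S,6S)-3,5,6-trimethylcyclohexa-2,4-dien-1-yl]-4,5-dihydro-1,3-oxazole | CC(C)[C@@H]1COC(=N1)[C@@H]1[C@H](C)C(C)=CC(C)=C1
A5 | alternative 3 | methyl 2-hydroxy-3,5,6-trimethylbenzoate | COC(=O)c1c(C)c(C)cc(C)c1O
A6 | alternative 3 | methyl 3-hydroxy-2,3,5-trimethyl-6-oxocyclohexa-1,4-diene-1-carboxylate (racemic) | COC(=O)C1=C(C)C(C)(O)C=C(C)C1=O
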